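## Structural features

Mollicellin A is a depsidone: two benzene rings, A and B, are joined twice, by a diaryl ether oxygen and by an aryl ester, so that a seven-membered lactone lies between them. Ring A carries in sequence a methyl group, one hydrogen, a hydroxyl, a formyl group, the ether oxygen and the lactone carbonyl. Ring B, in chromanone numbering, carries the ester oxygen on C7, the ether oxygen on C6 and a methyl group on C5, and is fused across C4a–C8a to a 2,2-dimethyl-2,3-dihydropyran-4-one, so C8 is its only C–H. There is no stereocentre. The fragile groups are the ortho-hydroxy aldehyde, the aryl ester lactone (opened by hydroxide or alkoxide) and the electron-rich trioxygenated ring B once its phenols are free. The real difficulty is ring B: five contiguous substituents, two adjacent oxygens (O6 and O7) that must be told apart because one becomes an ether and the other an ester, and a diaryl ether flanked by four ortho substituents. The key step uses the fact that the pyran oxygen on C8a is para to the C6 oxygen. That is the alkoxy/hydroxy relationship of a carbene benzannulation, with C8a as carbene carbon, C6 as inserted CO, C4a/C5 as alkyne carbons and C8/C7 as the vinyl group. The pyran oxygen itself can tie the alkyne to the carbene.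

## Logic of the disconnections

28 to 27: the O–CH3 bond of the ring A phenol is the last one made in reverse. A methyl ether ortho to the formyl group is the one ether that a chelating boron Lewis acid removes while lactone, ketone and the cyclic tertiary ether stay. The gain is that no earlier step has to carry a free salicylaldehyde phenol. The demand is that no second methyl ether ortho to a carbonyl exists, which holds.

27 to 26: the ester C(=O)–O bond of the seven-membered ring is cut, leaving a benzoic acid on ring A and the C7 phenol on ring B. This removes the most labile bond first and opens the tricyclic core to a plain diaryl ether. The forward step must activate an acid with two ortho substituents and close a seven-membered ring faster than chains form.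

26 to 25: two O–benzyl bonds are cut, the C7 ether and the ring A ester. Both partners of the lactonisation are then set free by one hydrogenolysis, and up to that point O7 is distinguishable from O6. The forward step must spare the formyl group and the aryl ketone.

25 to 18 and 23 (through 24): the aryl C–O bond between ring A and the C6 oxygen is cut. This is the convergent cut: the ring A carbon lies between a formyl and an ester group, which activate a fluoride for addition–elimination, and 18 has only its C6 hydroxyl free. The forward step must bring a phenoxide with two ortho neighbours onto a carbon with two ortho neighbours. The ketal of 24 is shed in the acidic work-up.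

23 to 22, 20 and 19: ring A is simplified at the C–CO2 bond (carbonylation of a bromide), the C–CHO bond (metalation between fluorine and methoxy) and the C–Br bond (bromination para to methoxy). Each cut uses a directing effect already present, so a benzene with three substituents suffices. The demand is regiocontrol at every stage, which the order of events supplies.

18 to 16 (key): three C–C bonds of ring B are cut at once, C8a–C4a, C5–C6 and C6–C7, and C6 returns to a CO ligand. Ring B and the pyran ring both disappear and an acyclic carbene complex remains. The forward step must insert the alkyne with the ketal-bearing carbon at the carbene carbon, insert CO, and tolerate ketal and benzyl ether.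

16 to 14 and 7 (through 15): the bond between carbene carbon and tether oxygen is cut, separating the chromium-bearing C3 unit from the metal-free alcohol. The demand, and the weakest point of the plan, is that a tertiary alcohol displaces carboxylate from an acyloxycarbene.

14 to 10 and 11, then 8: the carbene carbon–vinyl carbon bond is cut to a vinyllithium (12) and a CO ligand of 11; the C–Br bond of 10 leads back to 8. The forward steps need a Z β-alkoxyvinyllithium that is stable at low temperature.

7 to 5, then 3 and 4, then 2 and 1: the two ketal C–O bonds, the acyl–alkyne C–C bond, the amide C–N bond and the O–Si bond are cut in turn. The ketalisation must beat conjugate addition to the ynone, and the silyl group must keep the β-hydroxy carbonyl compounds from retro-aldol cleavage and oxa-Michael closure.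

## Other disconnections considered

Alternative 1: The cut removes the C5 methyl group and the C4a–alkyne bond from ring B of a finished depsidone, leaving the aryl iodide A1. In the forward step Pd(OAc)2 with a phosphine and a strained bicyclic alkene as mediator forms a palladacycle at the C–H next to the iodide. A methyl sulfonate methylates it through a tetravalent palladium intermediate, and after loss of the mediator a tertiary alkynol is coupled at the original C–I carbon to give A2.
- In favour: two C–C bonds are made late on a complete core, catalytically, and the gem-dimethyl carbinol comes from a commodity alkynol.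
- Against: A1 needs its own synthesis, with the trioxygenated ring B already built and O6/O7 already differentiated. Carbonate base near 100 °C endangers the lactone and the aldehyde. A2 still needs selective unmasking of one of two methyl ethers, Meyer–Schuster rearrangement and oxa-Michael closure.
- Comparison: on structure the chosen plan builds ring B and the pyran ring with the oxygens differentiated, while this one decorates an existing ring and closes none. On mechanism both are multi-event organometallic cascades; being catalytic in palladium and free of an untested carbene synthesis, Alternative 1 is the better. On step economy it is not shorter once A1 and the steps after A2 are counted.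

Alternative 2: The cut removes three C–C bonds of ring A, leading to A3, a ring B chromanone carrying a but-2-ynoate on O7 and an ethynyl ether on O6. In the forward step Cp*RuCl(cod) couples the two tethered alkynes to a ruthenacycle that takes up an ethynylboronate and gives A4, closing ring A and the lactone together.
- In favour: catalytic, fully atom-economic, no protecting group on ring A; on these points it is better than the chosen plan.
- Against: A3 presupposes the ring B chromanone with O6 and O7 differentiated, which is what the chosen key step delivers. The ethynyl ether must be made on a phenol with two ortho neighbours. The tether closes a seven-membered ring, which is slower than the usual five- or six-membered cases, and the orientation of the boryl alkyne is not secured. A4 lacks the formyl group, so boronate oxidation and an ortho-formylation with two open ortho positions follow on a base-labile depsidone.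
- Comparison: the same number of C–C bonds and two rings are formed, so it equals the chosen step in bond count. It is complementary in structure (ring A instead of ring B) and weaker in step economy because of the late oxidation and formylation.

Alternative 3: The cut removes three C–C bonds of ring A, leading to the diazo ketoester A5 and the ring B ethynyl ether A6. Wolff rearrangement of A5 gives an ester-substituted vinylketene, which adds to A6 by (2+2) cycloaddition; four-electron ring opening and six-electron closure then give the phenol A7.
- In favour: the regiochemistry is set by the polarisation of the ynol ether, no metal is needed in stoichiometric amount, and the ether oxygen comes from the ring B phenol, so no hindered diaryl ether coupling is required. On that last point it is better than the addition–elimination step of the chosen plan.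
- Against: A6 derives from the same differentiated chromanone phenol, so ring B must still be made. A 2-diazo-1,3-dicarbonyl compound needs photolysis for the Wolff step and its acylketene can dimerise. A7 lacks the formyl group and needs a late, regiochemically open formylation before lactonisation.
- Comparison: mechanistically it is a close relative of the chosen step (a vinylketene closing to a phenol) and forms as many C–C bonds, but only one ring. In step economy it is longer overall.

Key step: step 8

Assumption: the alkoxyvinyl unit of 12–16 is drawn Z as formed; push–pull isomerisation to E would change nothing downstream, because that carbon becomes the aromatic C7 of 18.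

## Route

Step 1
Reactants: 1 ethyl 3-hydroxy-3-methylbutanoate
Product: 2 ethyl 3-methyl-3-(triethylsilyloxy)butanoate
Conditions: Et3SiOTf, 2,6-lutidine, CH2Cl2, −78 → 0 °C
Reagents that add atoms: triethylsilyl trifluoromethanesulfonate, CC[Si](CC)(CC)OS(=O)(=O)C(F)(F)F
Why: Silylation of a tertiary alcohol with a silyl triflate and a hindered pyridine base; the ether blocks retro-aldol cleavage in steps 2 and 3 and oxa-Michael closure of the later ynone.

Step 2
Reactants: 2 ethyl 3-methyl-3-(triethylsilyloxy)butanoate
Product: 3 N-methoxy-N,3-dimethyl-3-(triethylsilyloxy)butanamide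
Conditions: MeNH(OMe)·HCl, i-PrMgCl, THF, −20 → 0 °C
Reagents that add atoms: N,O-dimethylhydroxylamine hydrochloride, CNOC.Cl
Why: Weinreb amide formation from an ester with the magnesium amide made in the flask; aminolysis should outrun α-deprotonation at this temperature.

Step 3
Reactants: 3 N-methoxy-N,3-dimethyl-3-(triethylsilyloxy)butanamide, 4 1-propynylmagnesium bromide
Product: 5 6-methyl-6-(triethylsilyloxy)hept-2-yn-4-one
Conditions: THF, 0 °C; aq NH4Cl
Reagents that add atoms: none
Why: Weinreb ketone synthesis; the chelated tetrahedral adduct prevents a second addition and releases the ynone only on quenching.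

Step 4
Reactants: 5 6-methyl-6-(triethylsilyloxy)hept-2-yn-4-one
Product: 7 2-methyl-1-[2-(prop-1-yn-1-yl)-1,3-dioxolan-2-yl]propan-2-ol, via triethylsilyl ether ketal 6 (not isolated)
Conditions: (Me3SiOCH2)2, Me3SiOTf (cat.), CH2Cl2, −78 → −20 °C; pyridine; then Bu4NF, THF, rt
Reagents that add atoms: 1,2-bis(trimethylsilyloxy)ethane, C[Si](C)(C)OCCO[Si](C)(C)C
Why: Noyori ketalisation, driven by formation of hexamethyldisiloxane and run cold so that 1,2-addition to the activated carbonyl precedes conjugate addition; fluoride then frees the tertiary alcohol without touching the ketal.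

Step 5
Reactants: 8 benzyl vinyl ether
Product: 10 (Z)-[(2-bromovinyl)oxy]methylbenzene, via benzyl 1,2-dibromoethyl ether 9 (not isolated)
Conditions: Br2, CH2Cl2, −78 °C; concentrate; PhNEt2, 90 °C
Reagents that add atoms: bromine, BrBr
Why: Bromine addition to the enol ether and amine-induced loss of HBr from the α-bromo ether, the standard route to 1-alkoxy-2-bromoethenes; the Z isomer should predominate (cis effect) and is purified from any E isomer.

Step 6
Reactants: 10 (Z)-[(2-bromovinyl)oxy]methylbenzene, 11 hexacarbonylchromium
Product: 14 tetramethylammonium pentacarbonyl[(Z)-3-(benzyloxy)-1-oxidoprop-2-en-1-ylidene]chromate, via (Z)-2-(benzyloxy)vinyllithium 12 (not isolated), via lithium acylchromate 13 (not isolated)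
Conditions: t-BuLi (2 equiv), Et2O, −78 °C; 11, THF, −78 → 0 °C; then Me4NBr, H2O
Reagents that add atoms: tetramethylammonium bromide, C[N+](C)(C)C.[Br-]
Why: Bromine–lithium exchange with retention gives the oxygen-chelated Z vinyllithium, which cannot undergo anti β-elimination and is used cold before benzylic metalation can compete; Fischer addition to a CO ligand and cation exchange give the storable acyl chromate salt.

Step 7
Reactants: 14 tetramethylammonium pentacarbonyl[(Z)-3-(benzyloxy)-1-oxidoprop-2-en-1-ylidene]chromate, 7 2-methyl-1-[2-(prop-1-yn-1-yl)-1,3-dioxolan-2-yl]propan-2-ol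
Product: 16 pentacarbonyl{[(Z)-2-(benzyloxy)vinyl]{[2-methyl-1-(2-(prop-1-yn-1-yl)-1,3-dioxolan-2-yl)propan-2-yl]oxy}carbene}chromium, via pivaloyloxycarbene complex 15 (not isolated)
Conditions: t-BuCOCl, CH2Cl2, −40 °C; then 7, −40 → 0 °C (14 and acid chloride in excess)
Reagents that add atoms: none
Why: Proposed new method: O-acylation of 14 gives acyloxycarbene 15, the metal analogue of a mixed anhydride, whose carbene carbon should add the tertiary alcohol and expel pivalate by addition–elimination; the closest known reaction type is alcoholysis of acyloxycarbene chromium complexes by primary and secondary alcohols; the pivaloyl group blocks attack at the acyl carbon and lengthens the life of 15, which gives the slow tertiary alcohol time to react.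

Step 8
Reactants: 16 pentacarbonyl{[(Z)-2-(benzyloxy)vinyl]{[2-methyl-1-(2-(prop-1-yn-1-yl)-1,3-dioxolan-2-yl)propan-2-yl]oxy}carbene}chromium
Product: 18 7-(benzyloxy)-2,2,5-trimethylspiro[chromane-4,2'-[1,3]dioxolan]-6-ol, via tricarbonylchromium arene complex 17 (not isolated)
Conditions: THF (0.01 M), 65 °C, Ar; then air, EtOAc, rt
Reagents that add atoms: none
Why: Loss of a cis CO ligand, possibly helped by the Z ether oxygen taking the vacant site as in tetracarbonyl chelates of ortho-alkoxyaryl carbenes, lets the tethered alkyne insert into the Cr=C bond to give a vinylcarbene. CO insertion then gives a vinylketene complex, six-electron electrocyclisation onto the benzyloxy-bearing vinyl carbon gives a cyclohexadienone, and tautomerisation gives the phenol as complex 17, which air releases. The closest known reaction type is the Dötz benzannulation of alkoxy(alkenyl)carbene chromium complexes in its intramolecular form with the alkyne tethered through the carbene oxygen. The pyran ring closes during alkyne insertion as a six-membered ring (carbene carbon, oxygen, C2, C3, C4, proximal alkyne carbon), favoured by the two quaternary centres of the tether. Ring B closes by the electrocyclisation of the dienylketene. No stereocentre is formed. The step needs the ketal-bearing alkyne carbon to bond to the carbene carbon: the short tether secures this, since the reverse orientation would put the new carbene carbon inside a strained ring. It also needs CO insertion instead of five-membered ring formation, which chromium with an alkenyl carbene normally gives. The conditions are neutral, so ketal and benzyl ether should survive; O6 emerges free and O7 benzylated.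

Step 9
Reactants: 19 1-fluoro-3-methoxy-5-methylbenzene
Product: 20 2-bromo-1-fluoro-5-methoxy-3-methylbenzene
Conditions: NBS, MeCN, 0 °C → rt
Reagents that add atoms: N-bromosuccinimide, O=C1CCC(=O)N1Br
Why: Electrophilic aromatic bromination para to the methoxy group, the usual outcome for 3,5-disubstituted anisoles.

Step 10
Reactants: 20 2-bromo-1-fluoro-5-methoxy-3-methylbenzene
Product: 22 3-bromo-2-fluoro-6-methoxy-4-methylbenzaldehyde, via aryllithium 21 (not isolated)
Conditions: LiTMP (from n-BuLi and 2,2,6,6-tetramethylpiperidine), THF, −78 °C; DMF; aq NH4Cl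
Reagents that add atoms: N,N-dimethylformamide, CN(C)C=O
Why: Directed ortho-metalation at the most acidic C–H, between fluorine and methoxy, by an amide base that does not exchange the bromide; the aryllithium is kept cold to avoid loss of LiF and is formylated by DMF.

Step 11
Reactants: 22 3-bromo-2-fluoro-6-methoxy-4-methylbenzaldehyde
Product: 23 benzyl 2-fluoro-3-formyl-4-methoxy-6-methylbenzoate
Conditions: Pd(OAc)2 (cat.), Xantphos, CO (1 atm), BnOH, Et3N, toluene, 80 °C
Reagents that add atoms: carbon monoxide, [C-]#[O+]; benzyl alcohol, OCc1ccccc1
Why: Palladium-catalysed alkoxycarbonylation of an aryl bromide with a wide-bite-angle diphosphine; with only an amine base and neutral alcohol the activated fluoride should stay in place.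

Step 12
Reactants: 18 7-(benzyloxy)-2,2,5-trimethylspiro[chromane-4,2'-[1,3]dioxolan]-6-ol, 23 benzyl 2-fluoro-3-formyl-4-methoxy-6-methylbenzoate
Product: 25 benzyl 2-{[7-(benzyloxy)-2,2,5-trimethyl-4-oxochroman-6-yl]oxy}-3-formyl-4-methoxy-6-methylbenzoate, via ketal diaryl ether 24 (not isolated)
Conditions: K2CO3, DMF, 70 °C, Ar; then 1 M HCl, THF, rt
Reagents that add atoms: water, O
Why: Nucleophilic aromatic substitution: the fluoride lies ortho to both formyl and ester groups and the methoxy group is meta to it, so the Meisenheimer adduct is well stabilised; dilute acid then hydrolyses the aryl ketone ketal through an oxocarbenium ion stabilised by the ring B oxygens.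

Step 13
Reactants: 25 benzyl 2-{[7-(benzyloxy)-2,2,5-trimethyl-4-oxochroman-6-yl]oxy}-3-formyl-4-methoxy-6-methylbenzoate
Product: 26 3-formyl-2-[(7-hydroxy-2,2,5-trimethyl-4-oxochroman-6-yl)oxy]-4-methoxy-6-methylbenzoic acid
Conditions: H2 (1 atm), Pd/C, EtOAc, rt, stopped at full debenzylation
Reagents that add atoms: none
Why: Catalytic hydrogenolysis of a benzyl ether and a benzyl ester, which should be faster than hydrogenation of the doubly ortho-substituted, electron-rich aldehyde and of the chromanone.

Step 14
Reactants: 26 3-formyl-2-[(7-hydroxy-2,2,5-trimethyl-4-oxochroman-6-yl)oxy]-4-methoxy-6-methylbenzoic acid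
Product: 27 mollicellin A methyl ether (the depsidone lactone of 26, ring A phenol as methyl ether)
Conditions: EDC·HCl, DMAP (cat.), CH2Cl2 (0.005 M), 0 °C → rt
Reagents that add atoms: none
Why: Carbodiimide (Steglich-type) esterification closing the seven-membered lactone, the classical depsidone ring closure from a diaryl ether hydroxy acid; high dilution disfavours chain formation.

Step 15
Reactants: 27 mollicellin A methyl ether
Product: 28 mollicellin A
Conditions: BCl3, CH2Cl2, −78 → 0 °C; H2O
Reagents that add atoms: none
Why: Chelation-controlled demethylation of the aryl methyl ether ortho to the formyl group; lactone, ketone and the cyclic tertiary ether are not chelated in this way and should remain.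

## Compound list

1 | ethyl 3-hydroxy-3-methylbutanoate | CCOC(=O)CC(C)(C)O | starting material
2 | ethyl 3-methyl-3-(triethylsilyloxy)butanoate | CCOC(=O)CC(C)(C)O[Si](CC)(CC)CC | intermediate
3 | N-methoxy-N,3-dimethyl-3-(triethylsilyloxy)butanamide | CON(C)C(=O)CC(C)(C)O[Si](CC)(CC)CC | intermediate
4 | 1-propynylmagnesium bromide | CC#C[Mg]Br | starting material
5 | 6-methyl-6-(triethylsilyloxy)hept-2-yn-4-one | CC#CC(=O)CC(C)(C)O[Si](CC)(CC)CC | intermediate
6 | triethyl{[2-methyl-1-(2-(prop-1-yn-1-yl)-1,3-dioxolan-2-yl)propan-2-yl]oxy}silane | CC#CC1(CC(C)(C)O[Si](CC)(CC)CC)OCCO1 | intermediate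
7 | 2-methyl-1-[2-(prop-1-yn-1-yl)-1,3-dioxolan-2-yl]propan-2-ol | CC#CC1(CC(C)(C)O)OCCO1 | intermediate
8 | benzyl vinyl ether | C=COCc1ccccc1 | starting material
9 | benzyl 1,2-dibromoethyl ether (racemic) | BrCC(Br)OCc1ccccc1 | intermediate
10 | (Z)-[(2-bromovinyl)oxy]methylbenzene | Br/C=C\OCc1ccccc1 | intermediate
11 | hexacarbonylchromium, Cr(CO)6 | O=C=[Cr](=C=O)(=C=O)(=C=O)(=C=O)=C=O | starting material
12 | (Z)-2-(benzyloxy)vinyllithium | [Li]/C=C\OCc1ccccc1 | intermediate
13 | lithium pentacarbonyl[(Z)-3-(benzyloxy)-1-oxidoprop-2-en-1-ylidene]chromate | [Li+].[O-]C(/C=C\OCc1ccccc1)=[Cr](=C=O)(=C=O)(=C=O)(=C=O)=C=O | intermediate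
14 | tetramethylammonium pentacarbonyl[(Z)-3-(benzyloxy)-1-oxidoprop-2-en-1-ylidene]chromate | C[N+](C)(C)C.[O-]C(/C=C\OCc1ccccc1)=[Cr](=C=O)(=C=O)(=C=O)(=C=O)=C=O | intermediate
15 | pentacarbonyl{[(Z)-2-(benzyloxy)vinyl](pivaloyloxy)carbene}chromium | CC(C)(C)C(=O)OC(/C=C\OCc1ccccc1)=[Cr](=C=O)(=C=O)(=C=O)(=C=O)=C=O | intermediate
16 | pentacarbonyl{[(Z)-2-(benzyloxy)vinyl]{[2-methyl-1-(2-(prop-1-yn-1-yl)-1,3-dioxolan-2-yl)propan-2-yl]oxy}carbene}chromium | O=C=[Cr](=C=O)(=C=O)(=C=O)(=C=O)=C(/C=C\OCc1ccccc1)OC(C)(C)CC1(C#CC)OCCO1 | intermediate
17 | tricarbonyl(η6-arene)chromium complex of 18 | CC1(C)CC2(OCCO2)c2c(C)c(O)c(OCc3ccccc3)cc2O1.O=C=[Cr](=C=O)=C=O | intermediate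
18 | 7-(benzyloxy)-2,2,5-trimethylspiro[chromane-4,2'-[1,3]dioxolan]-6-ol | CC1(C)CC2(OCCO2)c2c(C)c(O)c(OCc3ccccc3)cc2O1 | intermediate
19 | 1-fluoro-3-methoxy-5-methylbenzene (3-fluoro-5-methylanisole) | COc1cc(C)cc(F)c1 | starting material
20 | 2-bromo-1-fluoro-5-methoxy-3-methylbenzene | COc1cc(C)c(Br)c(F)c1 | intermediate
21 | (3-bromo-2-fluoro-6-methoxy-4-methylphenyl)lithium | COc1cc(C)c(Br)c(F)c1[Li] | intermediate
22 | 3-bromo-2-fluoro-6-methoxy-4-methylbenzaldehyde | COc1cc(C)c(Br)c(F)c1C=O | intermediate
23 | benzyl 2-fluoro-3-formyl-4-methoxy-6-methylbenzoate | COc1cc(C)c(C(=O)OCc2ccccc2)c(F)c1C=O | intermediate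
24 | benzyl 2-{[7-(benzyloxy)-2,2,5-trimethylspiro[chromane-4,2'-[1,3]dioxolan]-6-yl]oxy}-3-formyl-4-methoxy-6-methylbenzoate | COc1cc(C)c(C(=O)OCc2ccccc2)c(Oc2c(C)c3c(cc2OCc2ccccc2)OC(C)(C)CC32OCCO2)c1C=O | intermediate
25 | benzyl 2-{[7-(benzyloxy)-2,2,5-trimethyl-4-oxochroman-6-yl]oxy}-3-formyl-4-methoxy-6-methylbenzoate | COc1cc(C)c(C(=O)OCc2ccccc2)c(Oc2c(C)c3c(cc2OCc2ccccc2)OC(C)(C)CC3=O)c1C=O | intermediate
26 | 3-formyl-2-[(7-hydroxy-2,2,5-trimethyl-4-oxochroman-6-yl)oxy]-4-methoxy-6-methylbenzoic acid | COc1cc(C)c(C(=O)O)c(Oc2c(C)c3c(cc2O)OC(C)(C)CC3=O)c1C=O | intermediate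
27 | mollicellin A methyl ether (depsidone; ring A phenol as methyl ether) | Cc1cc(OC)c(C=O)c2c1C(=O)Oc1cc3c(c(C)c1O2)C(=O)CC(C)(C)O3 | intermediate
28 | mollicellin A | Cc1cc(O)c(C=O)c2c1C(=O)Oc1cc3c(c(C)c1O2)C(=O)CC(C)(C)O3 | target

## Step count and risk

Total step count: 15. Longest linear sequence: 10 steps (steps 1, 2, 3, 4, 7, 8, 12, 13, 14, 15).

Least certain steps:

Step 7 (carries the new-method label).
- Risk: addition of the hindered tertiary alcohol to the carbene carbon may be slower than thermal decay of the acyloxycarbene. The tertiary alkyl–oxygen bond of the product may also ionise and shed the tether as an alkene.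
- Fallback (known chemistry, gives up the carbene route to ring B; sets out from 1, comes back at 25): 1 is saponified with LiOH to 3-hydroxy-3-methylbutanoic acid F1. Purchased 2-methoxy-6-methylphenol F2 is oxidised para to its hydroxyl with potassium nitrosodisulfonate, (KSO3)2NO (Teuber oxidation), to 2-methoxy-6-methyl-1,4-benzoquinone F3, which Na2S2O4 reduces to 2-methoxy-6-methylbenzene-1,4-diol F4. F1 and F4 in BF3·OEt2 at 70 °C should give, by acylation para to the methoxy group and oxa-Michael closure on the unhindered hydroxyl, 6-hydroxy-7-methoxy-2,2,5-trimethylchroman-4-one F5. BBr3 gives 6,7-dihydroxy-2,2,5-trimethylchroman-4-one F6, and K2CO3 with one equivalent of benzyl bromide should alkylate the more acidic 7-hydroxyl (para to the carbonyl) to give 7-(benzyloxy)-6-hydroxy-2,2,5-trimethylchroman-4-one F7. F7 takes the place of 18 in step 12 (without the acid treatment) and gives 25.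

Step 8 (key step).
- Risk: the benzyloxy group makes the carbene complex and the vinylcarbene intermediate electron-rich, so CO loss may be sluggish or ring closure may occur without CO insertion, giving five-membered rings. The electron-rich phenol may also be oxidised during decomplexation.
- Fallback (removes the donor from the carbene and adds O7 afterwards; sets out from 7 and 11, comes back at 18): vinylmagnesium bromide and 11, then Me4NBr, give tetramethylammonium pentacarbonyl(1-oxidoprop-2-en-1-ylidene)chromate F8. Pivaloyl chloride and 7, as in step 7, give pentacarbonyl{{[2-methyl-1-(2-(prop-1-yn-1-yl)-1,3-dioxolan-2-yl)propan-2-yl]oxy}(vinyl)carbene}chromium F9, an ordinary alkoxy(alkenyl)carbene complex. Its tethered benzannulation gives 2,2,5-trimethylspiro[chromane-4,2'-[1,3]dioxolan]-6-ol F10. C7 is the only free ortho position of F10: IBX oxidises it to 2,2,5-trimethylspiro[chromene-4,2'-[1,3]dioxolane]-6,7-dione F11, Na2S2O4 reduces this to 2,2,5-trimethylspiro[chromane-4,2'-[1,3]dioxolane]-6,7-diol F12, and one equivalent of benzyl bromide with K2CO3 should alkylate the less hindered C7 hydroxyl to give 18.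

Step 12.
- Risk: attack of a phenoxide with two ortho neighbours on a carbon between formyl and ester groups may be slow, leaving time for oxidation of the phenoxide or displacement of fluoride by traces of hydroxide.
- Fallback (smaller electrophile, ester carbon introduced afterwards; sets out from 18 and 22, comes back at 27): 18 and 22 with K2CO3 in DMSO give 3-bromo-2-{[7-(benzyloxy)-2,2,5-trimethylspiro[chromane-4,2'-[1,3]dioxolan]-6-yl]oxy}-6-methoxy-4-methylbenzaldehyde F13. BCl3 with pentamethylbenzene at −78 °C and an aqueous acid work-up remove benzyl ether and ketal without touching the bromide, giving 3-bromo-2-[(7-hydroxy-2,2,5-trimethyl-4-oxochroman-6-yl)oxy]-6-methoxy-4-methylbenzaldehyde F14. Pd(OAc)2/Xantphos under CO with Et3N then closes the lactone by intramolecular aryloxycarbonylation to give 27.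

Step 11.
- Risk: benzyl alcohol may displace the activated fluoride during the carbonylation, or oxidative addition at the bromide between fluorine and methyl may be slow.
- Fallback (carboxyl before formyl; sets out from 20, comes back at 23): bromine–magnesium exchange on 20 with i-PrMgCl·LiCl and CO2 gives 2-fluoro-4-methoxy-6-methylbenzoic acid F15. Benzyl bromide and K2CO3 give benzyl 2-fluoro-4-methoxy-6-methylbenzoate F16. Magnesiation between fluorine and methoxy with the ester-tolerant amide base TMPMgCl·LiCl, then DMF, gives 23.

## Further compounds

F1 | step 7 | 3-hydroxy-3-methylbutanoic acid | CC(C)(O)CC(=O)O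
F2 | step 7 | 2-methoxy-6-methylphenol (purchased) | COc1cccc(C)c1O
F3 | step 7 | 2-methoxy-6-methyl-1,4-benzoquinone | COC1=CC(=O)C=C(C)C1=O
F4 | step 7 | 2-methoxy-6-methylbenzene-1,4-diol | COc1cc(O)cc(C)c1O
F5 | step 7 | 6-hydroxy-7-methoxy-2,2,5-trimethylchroman-4-one | COc1cc2c(c(C)c1O)C(=O)CC(C)(C)O2
F6 | step 7 | 6,7-dihydroxy-2,2,5-trimethylchroman-4-one | Oc1cc2c(c(C)c1O)C(=O)CC(C)(C)O2
F7 | step 7 | 7-(benzyloxy)-6-hydroxy-2,2,5-trimethylchroman-4-one | Cc1c(O)c(OCc2ccccc2)cc2c1C(=O)CC(C)(C)O2
F8 | step 8 | tetramethylammonium pentacarbonyl(1-oxidoprop-2-en-1-ylidene)chromate | C[N+](C)(C)C.[O-]C(C=C)=[Cr](=C=O)(=C=O)(=C=O)(=C=O)=C=O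
F9 | step 8 | pentacarbonyl{{[2-methyl-1-(2-(prop-1-yn-1-yl)-1,3-dioxolan-2-yl)propan-2-yl]oxy}(vinyl)carbene}chromium | O=C=[Cr](=C=O)(=C=O)(=C=O)(=C=O)=C(C=C)OC(C)(C)CC1(C#CC)OCCO1
F10 | step 8 | 2,2,5-trimethylspiro[chromane-4,2'-[1,3]dioxolan]-6-ol | CC1(C)CC2(OCCO2)c2c(C)c(O)ccc2O1
F11 | step 8 | 2,2,5-trimethylspiro[chromene-4,2'-[1,3]dioxolane]-6,7-dione | CC1(C)CC2(OCCO2)C2=C(C)C(=O)C(=O)C=C2O1
F12 | step 8 | 2,2,5-trimethylspiro[chromane-4,2'-[1,3]dioxolane]-6,7-diol | CC1(C)CC2(OCCO2)c2c(C)c(O)c(O)cc2O1
F13 | step 12 | 3-bromo-2-{[7-(benzyloxy)-2,2,5-trimethylspiro[chromane-4,2'-[1,3]dioxolan]-6-yl]oxy}-6-methoxy-4-methylbenzaldehyde | COc1cc(C)c(Br)c(Oc2c(C)c3c(cc2OCc2ccccc2)OC(C)(C)CC32OCCO2)c1C=O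
F14 | step 12 | 3-bromo-2-[(7-hydroxy-2,2,5-trimethyl-4-oxochroman-6-yl)oxy]-6-methoxy-4-methylbenzaldehyde | COc1cc(C)c(Br)c(Oc2c(C)c3c(cc2O)OC(C)(C)CC3=O)c1C=O
F15 | step 11 | 2-fluoro-4-methoxy-6-methylbenzoic acid | COc1cc(C)c(C(=O)O)c(F)c1
F16 | step 11 | benzyl 2-fluoro-4-methoxy-6-methylbenzoate | COc1cc(C)c(C(=O)OCc2ccccc2)c(F)c1
A1 | alternative 1 | depsidone aryl iodide (ring A as in 27; ring B with iodine at the carbon that becomes C4a, methoxy at the carbon that becomes C8a, hydrogen in place of the C5 methyl) | COc1cc(C)c2c(c1C=O)Oc1cc(I)c(OC)cc1OC2=O
A2 | alternative 1 | depsidone with ring B methyl and 3-hydroxy-3-methylbut-1-ynyl group in place | COc1cc(C)c2c(c1C=O)Oc1c(C)c(C#CC(C)(C)O)c(OC)cc1OC2=O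
A3 | alternative 2 | 6-(ethynyloxy)-2,2,5-trimethyl-4-oxochroman-7-yl but-2-ynoate | CC#CC(=O)Oc1cc2OC(C)(C)CC(=O)c2c(C)c1OC#C
A4 | alternative 2 | desformyl mollicellin A with a pinacol boronate in place of the hydroxyl | CC1(C)OB(OC1(C)C)c1cc(C)c2c(c1)Oc1c(C)c3c(cc1OC2=O)OC(C)(C)CC3=O
A5 | alternative 3 | benzyl 2-diazo-4-methyl-3-oxopent-4-enoate | C=C(C)C(=O)C(=[N+]=[N-])C(=O)OCc1ccccc1
A6 | alternative 3 | 7-(benzyloxy)-6-(ethynyloxy)-2,2,5-trimethylchroman-4-one | C#COc1c(C)c2c(cc1OCc1ccccc1)OC(C)(C)CC2=O
A7 | alternative 3 | benzyl 2-[(7-benzyloxy-2,2,5-trimethyl-4-oxochroman-6-yl)oxy]-4-hydroxy-6-methylbenzoate | O=C(OCc1ccccc1)c1c(C)cc(O)cc1Oc1c(C)c2c(cc1OCc1ccccc1)OC(C)(C)CC2=O
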